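# Design of a synthesis of pterocarpan 25 by three-component conjunctive coupling

## The problem

Compound 25 is a pterocarpan. A chroman (ring B) and a dihydrobenzofuran (ring C) share the C6a–C11a bond; ring A carries a 2,2-dimethyl-2H-pyran (ring E) at C3/C4 and ring D an (R)-3-hydroxy-2,2-dimethyldihydropyran (ring F) at C9/C10. There are three stereocentres: C6a (R) and C11a (R) at the cis B/C junction, and the isolated carbinol of ring F (R). Once ring B exists, ring C can only be fused cis, so C6a dictates C11a and only C6a has to be set absolutely. The ring F carbinol is too remote to steer or be steered and needs its own reagent control. The C11a–O bond is benzylic to ring A and is pushed by O5 (ortho) and the ring E oxygen (para), so it ionises in acid. This helps to close ring C, but loss of H6a from the cation would erase C6a. The ring E double bond is an electron-rich styrene that excludes hydrogenation, indiscriminate electrophilic halogen and strong acid, and both aryl rings are crowded 1,2,3,4-tetrasubstituted aryl ethers. Rings A/E and D/F share one substitution pattern, so both can descend from 2,2-dimethyl-2H-chromen-5-ol (5). The feature that opens the key step is the pair C11a/C6a: adjacent sp3 carbons, each with one aryl group (ring A on C11a, ring D on C6a), oxygen on C11a and the C6 oxymethylene on C6a. That is the pattern left when both ends of a 3-oxypropenylboron unit are arylated and boron is exchanged for oxygen.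

## Retrosynthesis

**Ring C, O11–C11a.** The last bond cut is O11–C11a, which gives the trans-isoflavan-4-ol 24 with O11 as a methoxymethyl ether. Stereochemistry decides for this cut over O5–C6. With ring B in place, O11 can capture an activated C11a only in the cis sense, so the configuration of the alcohol in 24 does not matter and only C6a must be right. If ring C were closed while ring B was still open, a 2,3-disubstituted dihydrobenzofuran would form, and its trans isomer is the stable one. Forward, an acid must remove the acetal and ionise C11a–OH without harming the ring E alkene.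

**Ring B, O5–C6.** Ring B is opened at O5–C6 to the phenol triol 23. A C4a–O5 cut would need a metal-mediated aryl ether synthesis on a halogenated ring A; the O5–C6 cut uses the native phenol and a primary alcohol in a Mitsunobu etherification. O11 must stay masked, because a free O11 would close a five-membered ether onto C6 faster than O5 closes the six-membered one. Forward, the primary C6–OH must be activated in preference to the hindered secondary hydroxyls at C11a and in ring F.

**Unmasking and C–B to C–O.** 23 is traced through 22 to boronic ester 21. Fluoride releases O5 (2-(trimethylsilyl)ethoxymethyl ether), C6–OH and the ring F carbinol (silyl ethers) in one operation and leaves the methoxymethyl ether. The C11a–OH of 22 is the oxidation product, with retention, of the C11a–B bond of 21. The phenol protecting groups are thus chosen for order of removal: fluoride-labile on O5, acid-labile on O11. An allyl ether on O5 was rejected because it is itself a substrate for zerovalent palladium and because an ortho-lithiated allyl aryl ether can cyclise onto its own alkene.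

**Key disconnection, C11a–C11b and C6a–C6b.** 21 is cut into three fragments: aryl bromide 7 (fragment 1, rings A and E), alkenylboronic ester 18 (fragment 2, carbons C11a, C6a, C6) and aryl iodide 13 (fragment 3, rings D and F). Against the classical C6a–C11a (aldol) cut, or two separate arylations, this cut makes both aryl–C(sp3) bonds in one operation, sets C6a and C11a together, and never places a carbonyl next to C6a. The forward reaction asks three things:
- The ate complex 20 must undergo palladium-induced 1,2-migration, not direct boron-to-palladium transfer. This is the known weakness of β-substituted alkenylboronates, so boron carries the bulky diol 15 instead of a simple diol.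
- Halide must be stripped from palladium (potassium triflate).
- The chiral ferrocenyl bisphosphine must select the Si face of C6a.

**Fragment 3.** The C–I bond of 13 is placed ortho to O11 by lithiation of 11, directed by the methoxymethyl group. 11 is the silyl ether of chromanol 10, which comes from chromene 8 through epoxide 9 by enantioselective manganese salen epoxidation and hydride opening at the benzylic carbon. 2,2-Dimethylchromenes are the best substrate class for this epoxidation, and it converts the ring E-type alkene of the common precursor into ring F. 8 is the methoxymethyl ether of 5.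

**Fragment 1 and the common phenol.** 7 is the 2-(trimethylsilyl)ethoxymethyl ether of bromophenol 6, and 6 comes from phenol 5 by amine-mediated ortho-bromination. C6 is the only free position ortho to the hydroxyl, so the free phenol itself carries the regiochemical information, and no organolithium meets the ring E styrene before the key step. Direct lithiation of the unbrominated ether in the key step was set aside, because any surplus butyllithium would put a butyl group on boron. The bromide is an isolable, purifiable carrier of the regiochemistry, and halogen–lithium exchange on it gives the ring A aryllithium in exact amount. Phenol 5 is cut via 3 into cyclohexane-1,3-dione (1) and prenal (2); this fixes oxygen at C5 without the regiochemical ambiguity of annulating a preformed aromatic diol.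

**Fragment 2.** 18 is the hydroboration product of silyl propargyl ether 16, transesterified with diol 15. Diol 15 is the double methyl adduct of acenaphthylene-1,2-dione (14).

## Roads not taken

**Alternative 1:** Ring D is cut at C10a–C10, C8–C9 and C6b–C10a and built by benzannulation on a preformed isoflavan. Long-wavelength irradiation of diazo enone A2 triggers Wolff rearrangement, cycloaddition with siloxyalkyne A3, four-electron ring opening and six-electron closure to phenol A1.
- Merits: the full ring D pattern (O11–H, prenyl on C10, silyloxy on C9) arrives regiospecifically under neutral conditions, and no hindered aryl halide has to be coupled. In this respect it is better than the chosen plan, whose key step must join two ortho-oxygenated aryl partners at a metal.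
- Weak points: A2 already contains C6a and C11a, so the key step solves no stereochemical problem and a separate asymmetric synthesis of the isoflavan is needed first. H6a of A2 is γ to the enone and can be lost by vinylogous enolisation. The 2H-chromene of ring E is itself photoactive. After A1, ring F must still be made by enantioselective epoxidation of the prenyl group and a 6-endo closure that competes with 5-exo, and ring C is still open.
- Comparison: the chosen plan gets the regiochemistry of both aryl rings cheaply from one phenol, puts the stereochemical work into the bond-forming step, and is shorter after the key step.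

**Alternative 2:** The C6a–C11a bond and ring C are cut together. Dirhodium tetrakis[N-phthaloyl-(S)-tert-leucinate], Rh2(S-PTTL)4, a dimer of divalent rhodium, decomposes aryl diazoacetate A5, and the carbene inserts into the benzylic C11a–H bond to give cis-dihydrobenzofuran ester A4.
- Merits: one catalytic step makes the central bond, ring C and both stereocentres directly in the cis relationship of the target. This is stereochemically more direct than the chosen plan, in which C11a is provisional and is re-formed at the end.
- Weak points: the electron-rich ring E alkene competes for the electrophilic carbene by cyclopropanation. The C11a–H bond is flanked by an ortho pivalate. In A4, C6a is benzylic and α to an ester, so it can epimerise to trans during ester reduction and pivalate removal. A5 needs an ionisation-prone 2,4-dioxygenated benzyl electrophile and a diazo transfer, in a longer linear sequence.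
- Comparison: the chosen plan sets against the directness of A4 its convergence (three fragments, two from one phenol), the absence of a carbene chemoselectivity problem, and a C6a that is never α to a carbonyl. Both routes still need ring B closed afterwards.

**Alternative 3:** Ring B is cut at C11b–C11a and O5–C6. Phenylboronic acid with a carboxylic acid condenses phenol A7 with 2-arylacrolein A8 by ortho-hydroxyalkylation, dehydration and oxa-6π closure to isoflav-3-ene A6.
- Merits: it is the shortest way to the A/B/D skeleton, from a cheap phenol and without organometallic reagents. Up to the skeleton it is more step-economic than the chosen plan.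
- Weak points: A6 has neither C6a nor C11a. Both centres and the C11a oxygen would have to come from an asymmetric hydroboration-type addition to a trisubstituted styrenyl alkene, for which enantiocontrol is unreliable. A7 has two ortho positions. Ring E must still be annulated on ring A, with the angular-versus-linear question reopened. A8 is prone to polymerisation.
- Comparison: the chosen plan is longer to the skeleton but sets stereochemistry in the C–C bond-forming step and carries ring E from the start.

Key step: step 12

Remark 1: tert-butyldimethyl(prop-2-ynyloxy)silane (16) is taken as a purchased material; it is one silylation away from propargyl alcohol.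
Remark 2: the sense of induction of the ferrocenyl ligand in step 12 is assigned by analogy with simpler alkenylboron ate complexes; its mirror image is equally available and would be used if the analogy fails.
Remark 3: ate complex 20 is drawn without configuration at boron; both orientations lead to 21.

## Route

Step 1
Reactants: 1 cyclohexane-1,3-dione; 2 3-methylbut-2-enal (prenal)
Product: 3 2,2-dimethyl-7,8-dihydro-2H-chromen-5(6H)-one
Conditions: ethylenediammonium diacetate (10 mol%), MeOH, rt
Reagents that add atoms: none
Why: Knoevenagel condensation followed by oxa-6π electrocyclisation of the 1-oxatriene (formal (3+3) annulation); the dione fixes the oxygen that becomes O at C5 of the chromene.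

Step 2
Reactants: 3 2,2-dimethyl-7,8-dihydro-2H-chromen-5(6H)-one
Product: 5 2,2-dimethyl-2H-chromen-5-ol, via selenide 4 (not isolated)
Conditions: LiN(i-Pr)2, THF, −78 °C; PhSeCl, −78 °C; then 30% H2O2, pyridine, CH2Cl2, 0 °C → rt
Reagents that add atoms: none
Why: The kinetic α'-enolate of the vinylogous ester is selenenylated; oxidation at selenium and syn-elimination (selenoxide elimination) introduce the C6–C7 double bond, and enolisation of the resulting keto form gives the aromatic phenol.

Step 3
Reactants: 5 2,2-dimethyl-2H-chromen-5-ol
Product: 6 6-bromo-2,2-dimethyl-2H-chromen-5-ol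
Conditions: NBS (1.0 equiv, added slowly), i-Pr2NH (10 mol%), CH2Cl2, 0 °C
Reagents that add atoms: N-bromosuccinimide, O=C1CCC(=O)N1Br
Why: Amine-mediated ortho-bromination of a phenol (electrophilic aromatic substitution): the N-bromoamine formed in the flask is hydrogen-bonded to the hydroxyl and delivers bromine to C6, the only free ortho position and also para to the ring oxygen, in preference to C8; the phenol should react faster than the ring E alkene with this mild bromine donor.

Step 4
Reactants: 6 6-bromo-2,2-dimethyl-2H-chromen-5-ol
Product: 7 6-bromo-2,2-dimethyl-5-{[2-(trimethylsilyl)ethoxy]methoxy}-2H-chromene (fragment 1)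
Conditions: SEMCl, i-Pr2NEt, CH2Cl2, 0 °C → rt
Reagents that add atoms: 2-(trimethylsilyl)ethoxymethyl chloride, C[Si](C)(C)CCOCCl
Why: Williamson-type O-alkylation of the phenol by the chloromethyl ether; this acetal survives the halogen–lithium exchange and the palladium chemistry of step 12 and is later cleaved by fluoride while the methoxymethyl ether on ring D stays.

Step 5
Reactants: 5 2,2-dimethyl-2H-chromen-5-ol
Product: 8 5-(methoxymethoxy)-2,2-dimethyl-2H-chromene
Conditions: MOMCl, i-Pr2NEt, CH2Cl2, 0 °C → rt
Reagents that add atoms: chloromethyl methyl ether, COCCl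
Why: O-alkylation as in step 4; the methoxymethyl group protects the phenol from the oxidant of step 6, directs the lithiation of step 9, and is the acid-labile mask of O11.

Step 6
Reactants: 8 5-(methoxymethoxy)-2,2-dimethyl-2H-chromene
Product: 9 (3R,4R)-3,4-epoxy-5-(methoxymethoxy)-2,2-dimethylchromane
Conditions: (R,R)-N,N'-bis(3,5-di-tert-butylsalicylidene)-1,2-cyclohexanediaminomanganese chloride (4 mol%), 4-phenylpyridine N-oxide, aq. NaOCl (pH 11.3 buffer), CH2Cl2, 0 °C
Reagents that add atoms: sodium hypochlorite, [Na+].[O-]Cl
Why: Jacobsen epoxidation; cis-disubstituted aryl alkenes of the 2,2-dimethylchromene type are its best substrate class, and the (R,R) catalyst is the antipode that gives (3R,4R)-epoxides in this series; the C3 configuration set here becomes the ring F carbinol.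

Step 7
Reactants: 9 (3R,4R)-3,4-epoxy-5-(methoxymethoxy)-2,2-dimethylchromane
Product: 10 (3R)-5-(methoxymethoxy)-2,2-dimethylchroman-3-ol
Conditions: LiAlH4, THF, 0 °C (crude 9 used directly)
Reagents that add atoms: none
Why: Hydride opens the epoxide at benzylic C4, which is activated and, unlike C3, not neopentyl; the C3–O bond is untouched, so the (R) carbinol is kept and the acetal is inert.

Step 8
Reactants: 10 (3R)-5-(methoxymethoxy)-2,2-dimethylchroman-3-ol
Product: 11 tert-butyl{[(3R)-5-(methoxymethoxy)-2,2-dimethylchroman-3-yl]oxy}dimethylsilane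
Conditions: TBSOTf, 2,6-lutidine, CH2Cl2, −78 → 0 °C
Reagents that add atoms: tert-butyldimethylsilyl trifluoromethanesulfonate, CC(C)(C)[Si](C)(C)OS(=O)(=O)C(F)(F)F
Why: Silylation of a hindered secondary alcohol needs the silyl triflate; the silyl ether removes the acidic proton before the organolithium steps and falls to fluoride in step 14.

Step 9
Reactants: 11 tert-butyl{[(3R)-5-(methoxymethoxy)-2,2-dimethylchroman-3-yl]oxy}dimethylsilane
Product: 13 tert-butyl{[(3R)-6-iodo-5-(methoxymethoxy)-2,2-dimethylchroman-3-yl]oxy}dimethylsilane (fragment 3), via aryllithium 12 (not isolated)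
Conditions: n-BuLi, THF, −20 → 0 °C; then I2, −78 °C → rt
Reagents that add atoms: iodine, II
Why: Directed ortho-metalation by the methoxymethyl group places lithium on C6, ortho to the future O11, and iodine quenches it; with ring F saturated, the only competitor is C8 beside the ring oxygen.

Step 10
Reactants: 14 acenaphthylene-1,2-dione
Product: 15 (1R,2S)-1,2-dimethyl-1,2-dihydroacenaphthylene-1,2-diol (cis)
Conditions: AlMe3, toluene, 0 °C → rt; aq. acid work-up, recrystallisation
Reagents that add atoms: trimethylaluminium, C[Al](C)C
Why: Double 1,2-addition of methyl to the diketone; the second methyl should enter anti to the bulky aluminoxy group and so give the cis diol, which is also the only isomer able to form a cyclic boronic ester.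

Step 11
Reactants: 16 tert-butyldimethyl(prop-2-yn-1-yloxy)silane; 15 (1R,2S)-1,2-dimethyl-1,2-dihydroacenaphthylene-1,2-diol
Product: 18 (E)-3-(tert-butyldimethylsilyloxy)prop-1-enylboronic ester of diol 15 (fragment 2), via catechol boronate 17 (not isolated)
Conditions: catecholborane, dicyclohexylborane (5 mol%), THF, rt; then 15, rt; aq. NaOH wash
Reagents that add atoms: catecholborane, B1Oc2ccccc2O1
Why: Syn-hydroboration of the terminal alkyne puts boron on the terminal carbon and gives the E-alkenyl catechol ester, which exchanges readily with the aliphatic cis diol to the hindered, chromatography-stable boronic ester.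

Step 12
Reactants: 7 6-bromo-2,2-dimethyl-5-{[2-(trimethylsilyl)ethoxy]methoxy}-2H-chromene (fragment 1); 18 (E)-3-(tert-butyldimethylsilyloxy)prop-1-enylboronic ester of diol 15 (fragment 2); 13 tert-butyl{[(3R)-6-iodo-5-(methoxymethoxy)-2,2-dimethylchroman-3-yl]oxy}dimethylsilane (fragment 3)
Product: 21 (1S,2R)-3-(tert-butyldimethylsilyloxy)-1-(ring A aryl)-2-(ring D aryl)propylboronic ester of diol 15 (full name in the compound list), via aryllithium 19 (not isolated), via lithium borate complex 20 (not isolated)
Conditions: 7, t-BuLi (2 equiv), Et2O, −78 °C; then 18, −78 °C → rt; solvent exchange to THF; 13, Pd(OAc)2 (3 mol%), (Rp,Rp)-1,1'-bis[bis(4-methoxy-3,5-dimethylphenyl)phosphino]-2,2'-bis[(S)-(dimethylamino)(phenyl)methyl]ferrocene (3.6 mol%), KOTf (2 equiv), THF, 60 °C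
Reagents that add atoms: none
Why: Bromine–lithium exchange on 7 gives aryllithium 19, which adds to the Lewis acidic boron of 18 to give ate complex 20. Zerovalent palladium inserts into the C–I bond of 13, and potassium triflate precipitates iodide and bromide, so that a cationic aryl complex of divalent palladium binds the alkene of 20. Ring A then migrates from boron to C11a while palladium bonds to C6a on the opposite face (1,2-metallate shift, anti addition), and reductive elimination with retention forms C6a–C6b and returns zerovalent palladium. The closest known reaction type is the enantioselective palladium-catalysed conjunctive cross-coupling of β-substituted alkenylboron ate complexes carrying diol 15 with aryl electrophiles. No ring closes. C6a (R) is set by the ligand, which must present the Si face of C6a (CH2OSi > C11a > H) to palladium; C11a (S in 21) follows from the anti addition to the E-alkene and is provisional, because step 16 re-forms it. The step needs the metallate shift to outrun direct boron-to-palladium transfer and β-hydride or β-silyloxy elimination; the hindered diol on boron, the fast reductive elimination from the wide-bite-angle bisphosphine and the poor leaving-group ability of the silyl ether secure this, and the ring E alkene, not being part of an ate complex, is not activated toward the aryl palladium.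

Step 13
Reactants: 21 (1S,2R)-3-(tert-butyldimethylsilyloxy)-1-(ring A aryl)-2-(ring D aryl)propylboronic ester of diol 15
Product: 22 (1S,2R)-3-(tert-butyldimethylsilyloxy)-1-(ring A aryl)-2-(ring D aryl)propan-1-ol (full name in the compound list)
Conditions: 30% H2O2, 3 M NaOH, THF, 0 °C → rt
Reagents that add atoms: hydrogen peroxide, OO
Why: Hydroperoxide adds to boron and C11a shifts from boron to oxygen with retention (oxidation of a boronic ester), giving the (1S) alcohol; the electron-rich alkene, the acetals and the silyl ethers are inert to cold basic peroxide.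

Step 14
Reactants: 22 (1S,2R)-3-(tert-butyldimethylsilyloxy)-1-(ring A aryl)-2-(ring D aryl)propan-1-ol
Product: 23 (1S,2R)-1-(5-hydroxy-2,2-dimethyl-2H-chromen-6-yl)-2-[(3R)-3-hydroxy-5-(methoxymethoxy)-2,2-dimethylchroman-6-yl]propane-1,3-diol
Conditions: TBAF (excess), THF/DMPU, 60 °C
Reagents that add atoms: none
Why: Fluoride cleaves both silyl ethers and, by attack at silicon and fragmentation to ethene and formaldehyde, the 2-(trimethylsilyl)ethoxymethyl acetal; the methoxymethyl ether on O11 is unaffected, so O5 is the only free phenol.

Step 15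
Reactants: 23 (1S,2R)-1-(5-hydroxy-2,2-dimethyl-2H-chromen-6-yl)-2-[(3R)-3-hydroxy-5-(methoxymethoxy)-2,2-dimethylchroman-6-yl]propane-1,3-diol
Product: 24 (3R,4S)-3-[(3R)-3-hydroxy-5-(methoxymethoxy)-2,2-dimethylchroman-6-yl]-8,8-dimethyl-3,4-dihydro-2H,8H-pyrano[2,3-f]chromen-4-ol
Conditions: PPh3, DIAD, THF (dilute), 0 °C
Reagents that add atoms: none
Why: Mitsunobu etherification: the primary C6–OH forms the alkoxyphosphonium fastest and the O5 phenoxide, the only acidic partner, closes ring B by 6-exo-tet displacement at C6 without touching a stereocentre; O5 cannot reach C11a (four-membered ring) and O11 is masked.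

Step 16
Reactants: 24 (3R,4S)-3-[(3R)-3-hydroxy-5-(methoxymethoxy)-2,2-dimethylchroman-6-yl]-8,8-dimethyl-3,4-dihydro-2H,8H-pyrano[2,3-f]chromen-4-ol
Product: 25 the target, (6aR,11aR)-pterocarpan with a 2,2-dimethyl-2H-pyran fused at C3/C4 and an (R)-3-hydroxy-2,2-dimethyldihydropyran fused at C9/C10
Conditions: HCl (1 M in MeOH), 0 °C → rt
Reagents that add atoms: none
Why: Acid cleaves the methoxymethyl acetal and ionises the C11a–OH bond (cation stabilised by O5 ortho and the ring E oxygen para), and O11 captures the cation by 5-exo closure of ring C (acid-mediated benzylic etherification); only the cis B/C fusion is attainable, so C6a sets C11a as (R), and reversible capture of the cation by methanol limits loss of H6a.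

## Compound list

1 | cyclohexane-1,3-dione | O=C1CCCC(=O)C1 | starting material
2 | 3-methylbut-2-enal (prenal) | CC(C)=CC=O | starting material
3 | 2,2-dimethyl-7,8-dihydro-2H-chromen-5(6H)-one | CC1(C)C=CC2=C(CCCC2=O)O1 | intermediate
4 | 2,2-dimethyl-6-(phenylselanyl)-7,8-dihydro-2H-chromen-5(6H)-one (racemic, formed in the flask) | CC1(C)C=CC2=C(CCC([Se]c3ccccc3)C2=O)O1 | intermediate
5 | 2,2-dimethyl-2H-chromen-5-ol | CC1(C)C=Cc2c(O)cccc2O1 | intermediate
6 | 6-bromo-2,2-dimethyl-2H-chromen-5-ol | CC1(C)C=Cc2c(O)c(Br)ccc2O1 | intermediate
7 | 6-bromo-2,2-dimethyl-5-{[2-(trimethylsilyl)ethoxy]methoxy}-2H-chromene (fragment 1) | CC1(C)C=Cc2c(OCOCC[Si](C)(C)C)c(Br)ccc2O1 | intermediate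
8 | 5-(methoxymethoxy)-2,2-dimethyl-2H-chromene | CC1(C)C=Cc2c(OCOC)cccc2O1 | intermediate
9 | (3R,4R)-3,4-epoxy-5-(methoxymethoxy)-2,2-dimethylchromane | COCOc1cccc2OC(C)(C)[C@@H]3O[C@@H]3c12 | intermediate
10 | (3R)-5-(methoxymethoxy)-2,2-dimethylchroman-3-ol | COCOc1cccc2OC(C)(C)[C@H](O)Cc12 | intermediate
11 | tert-butyl{[(3R)-5-(methoxymethoxy)-2,2-dimethylchroman-3-yl]oxy}dimethylsilane | COCOc1cccc2OC(C)(C)[C@H](O[Si](C)(C)C(C)(C)C)Cc12 | intermediate
12 | [(3R)-3-(tert-butyldimethylsilyloxy)-5-(methoxymethoxy)-2,2-dimethylchroman-6-yl]lithium (formed in the flask) | COCOc1c([Li])ccc2OC(C)(C)[C@H](O[Si](C)(C)C(C)(C)C)Cc12 | intermediate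
13 | tert-butyl{[(3R)-6-iodo-5-(methoxymethoxy)-2,2-dimethylchroman-3-yl]oxy}dimethylsilane (fragment 3) | COCOc1c(I)ccc2OC(C)(C)[C@H](O[Si](C)(C)C(C)(C)C)Cc12 | intermediate
14 | acenaphthylene-1,2-dione | O=C1C(=O)c2cccc3cccc1c23 | starting material
15 | (1R,2S)-1,2-dimethyl-1,2-dihydroacenaphthylene-1,2-diol (cis, meso) | C[C@@]1(O)c2cccc3cccc(c23)[C@]1(C)O | intermediate
16 | tert-butyldimethyl(prop-2-yn-1-yloxy)silane | C#CCO[Si](C)(C)C(C)(C)C | starting material
17 | 2-[(E)-3-(tert-butyldimethylsilyloxy)prop-1-enyl]-1,3,2-benzodioxaborole (formed in the flask) | CC(C)(C)[Si](C)(C)OC/C=C/B1Oc2ccccc2O1 | intermediate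
18 | (E)-3-(tert-butyldimethylsilyloxy)prop-1-enylboronic ester of diol 15 (fragment 2) | CC(C)(C)[Si](C)(C)OC/C=C/B1O[C@]2(C)c3cccc4cccc(c34)[C@]2(C)O1 | intermediate
19 | (2,2-dimethyl-5-{[2-(trimethylsilyl)ethoxy]methoxy}-2H-chromen-6-yl)lithium (formed in the flask) | CC1(C)C=Cc2c(OCOCC[Si](C)(C)C)c([Li])ccc2O1 | intermediate
20 | lithium borate (ate complex) of boronic ester 18 carrying the ring A aryl group of 19 on boron (formed in the flask, both orientations at boron) | [Li+].CC(C)(C)[Si](C)(C)OC/C=C/[B-]1(c2ccc3OC(C)(C)C=Cc3c2OCOCC[Si](C)(C)C)O[C@]2(C)c3cccc4cccc(c34)[C@]2(C)O1 | intermediate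
21 | (1S,2R)-3-(tert-butyldimethylsilyloxy)-2-[(3R)-3-(tert-butyldimethylsilyloxy)-5-(methoxymethoxy)-2,2-dimethylchroman-6-yl]-1-(2,2-dimethyl-5-{[2-(trimethylsilyl)ethoxy]methoxy}-2H-chromen-6-yl)propylboronic ester of diol 15 | CC(C)(C)[Si](C)(C)OC[C@H]([C@H](B1O[C@]2(C)c3cccc4cccc(c34)[C@]2(C)O1)c1ccc2OC(C)(C)C=Cc2c1OCOCC[Si](C)(C)C)c1ccc2OC(C)(C)[C@H](O[Si](C)(C)C(C)(C)C)Cc2c1OCOC | intermediate
22 | (1S,2R)-3-(tert-butyldimethylsilyloxy)-2-[(3R)-3-(tert-butyldimethylsilyloxy)-5-(methoxymethoxy)-2,2-dimethylchroman-6-yl]-1-(2,2-dimethyl-5-{[2-(trimethylsilyl)ethoxy]methoxy}-2H-chromen-6-yl)propan-1-ol | CC(C)(C)[Si](C)(C)OC[C@H]([C@H](O)c1ccc2OC(C)(C)C=Cc2c1OCOCC[Si](C)(C)C)c1ccc2OC(C)(C)[C@H](O[Si](C)(C)C(C)(C)C)Cc2c1OCOC | intermediate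
23 | (1S,2R)-1-(5-hydroxy-2,2-dimethyl-2H-chromen-6-yl)-2-[(3R)-3-hydroxy-5-(methoxymethoxy)-2,2-dimethylchroman-6-yl]propane-1,3-diol | OC[C@H]([C@H](O)c1ccc2OC(C)(C)C=Cc2c1O)c1ccc2OC(C)(C)[C@H](O)Cc2c1OCOC | intermediate
24 | (3R,4S)-3-[(3R)-3-hydroxy-5-(methoxymethoxy)-2,2-dimethylchroman-6-yl]-8,8-dimethyl-3,4-dihydro-2H,8H-pyrano[2,3-f]chromen-4-ol | CC1(C)C=Cc2c(ccc3c2OC[C@@H](c2ccc4OC(C)(C)[C@H](O)Cc4c2OCOC)[C@@H]3O)O1 | intermediate
25 | (6aR,11aR)-pterocarpan with a 2,2-dimethyl-2H-pyran fused at C3/C4 (oxygen on C3) and an (R)-3-hydroxy-2,2-dimethyl-3,4-dihydro-2H-pyran fused at C9/C10 (oxygen on C9) | CC1(C)C=Cc2c(ccc3c2OC[C@H]2c4ccc5c(c4O[C@@H]32)C[C@@H](O)C(C)(C)O5)O1 | target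

## Step count and risk

Total: 16 steps. Longest linear sequence: 12 steps (steps 1, 2, 5, 6, 7, 8, 9, 12, 13, 14, 15, 16).

**Step 12 (key step).** The most likely failure is direct transfer of the alkenyl or aryl group from boron to palladium (plain cross-coupling) in place of the metallate shift. The β-substituent and the ortho-oxygen substituents on both aryl partners favour this, and residual halide on palladium makes it worse. Elimination from the alkylpalladium at C6a and weak facial selectivity are the lesser risks.

Fallback: the same C6a/C11a pair is built by an Evans syn-aldol reaction. Its closed transition state gives the same relative configuration as anti addition to the E-alkene. It sets out from 7 and 13 and returns at 23.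
- Bromide 7 is lithiated (t-BuLi, Et2O, −78 °C) and formylated with DMF to 2,2-dimethyl-5-{[2-(trimethylsilyl)ethoxy]methoxy}-2H-chromene-6-carbaldehyde F1.
- Iodide 13 is coupled with BrZnCH2CO2Et under Pd(dba)2 and P(t-Bu)3 (zerovalent palladium) to ethyl arylacetate F2.
- F2 is saponified (LiOH) to arylacetic acid F3.
- F3 is joined through its mixed pivalic anhydride to lithiated (S)-4-benzyloxazolidin-2-one, giving imide F4.
- Enolisation of F4 with Bu2BOTf and i-Pr2NEt and addition to F1 should give the (2S,3S) syn-aldol adduct F5.
- LiBH4 removes the auxiliary reductively and gives (1S,2R)-diol F6.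
- The fluoride treatment of step 14 converts F6 into 23.

**Step 3.** Bromine may enter at C8 (para to the hydroxyl, ortho to the ring oxygen) or twice, or the bromine donor may attack the electron-rich ring E alkene. Fallback: the halogen is placed by directed metalation instead of electrophilic substitution. From 5, SEMCl and i-Pr2NEt (CH2Cl2, 0 °C → rt) give 2,2-dimethyl-5-{[2-(trimethylsilyl)ethoxy]methoxy}-2H-chromene F7. n-BuLi (THF, −20 → 0 °C) then lithiates C6, the only position ortho to the acetal, and a quench with BrCCl2CCl2Br returns the route at 7. The caveat is addition of butyllithium to the styrene-type double bond, which low temperature should hold back.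

**Step 6 (with step 7).** The epoxide of so electron-rich a chromene may open or rearrange during the two-phase oxidation or work-up, with loss of material and of enantiomeric purity. Fallback: from 8, hydroboration–oxidation (BH3·SMe2; H2O2, NaOH) gives racemic chromanol F8, and Dess–Martin periodinane gives 5-(methoxymethoxy)-2,2-dimethylchroman-3-one F9. Corey–Bakshi–Shibata reduction with (S)-1-methyl-3,3-diphenyltetrahydro-1H,3H-pyrrolo[1,2-c][1,3,2]oxazaborole and BH3·SMe2 returns the route at 10; the quaternary C2 acts as the large group and the benzylic methylene as the small one.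

**Step 15.** The Mitsunobu reagent may activate the benzylic C11a–OH, which sits ortho to the free O5 phenol. Loss of phosphine oxide would then give an ortho-quinone methide whose tautomerisation erases C6a. Fallback: ring B is closed before oxygen is placed on C11a. From 21, the fluoride conditions of step 14 give phenol diol boronic ester F10; the Mitsunobu conditions of step 15 give isoflavan-4-ylboronic ester F11, which has no benzylic hydroxyl; the oxidation of step 13 returns the route at 24. The caveat is protodeboronation of the benzylic boronic ester by fluoride, which the hindered diol should slow.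

**Step 16.** During the time the acetal needs to cleave, the C11a cation may lose H6a (elimination toward the isoflav-3-ene, destroying C6a), or the acid may add to the ring E alkene. Fallback: a thioether relay that forms the cation only when the free phenol is ready to trap it. From 24, PhSH and ZnBr2 (CH2Cl2, −20 °C) capture the cation irreversibly with the soft nucleophile and remove the methoxymethyl group in the same pot, giving 4-(phenylsulfanyl)isoflavan phenol F12 as a mixture of C4 epimers. AgOTf (CH2Cl2, 0 °C) then activates sulfur and O11 closes ring C, returning the route at 25.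

## Further compounds

F1 | step 12 | 2,2-dimethyl-5-{[2-(trimethylsilyl)ethoxy]methoxy}-2H-chromene-6-carbaldehyde | O=Cc1ccc2OC(C)(C)C=Cc2c1OCOCC[Si](C)(C)C
F2 | step 12 | ethyl 2-[(3R)-3-(tert-butyldimethylsilyloxy)-5-(methoxymethoxy)-2,2-dimethylchroman-6-yl]acetate | CCOC(=O)Cc1ccc2OC(C)(C)[C@H](O[Si](C)(C)C(C)(C)C)Cc2c1OCOC
F3 | step 12 | 2-[(3R)-3-(tert-butyldimethylsilyloxy)-5-(methoxymethoxy)-2,2-dimethylchroman-6-yl]acetic acid | OC(=O)Cc1ccc2OC(C)(C)[C@H](O[Si](C)(C)C(C)(C)C)Cc2c1OCOC
F4 | step 12 | (4S)-4-benzyl-3-{2-[(3R)-3-(tert-butyldimethylsilyloxy)-5-(methoxymethoxy)-2,2-dimethylchroman-6-yl]acetyl}oxazolidin-2-one | O=C(Cc1ccc2OC(C)(C)[C@H](O[Si](C)(C)C(C)(C)C)Cc2c1OCOC)N1[C@@H](Cc2ccccc2)COC1=O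
F5 | step 12 | (4S)-4-benzyl-3-[(2S,3S)-2-[(3R)-3-(tert-butyldimethylsilyloxy)-5-(methoxymethoxy)-2,2-dimethylchroman-6-yl]-3-(2,2-dimethyl-5-{[2-(trimethylsilyl)ethoxy]methoxy}-2H-chromen-6-yl)-3-hydroxypropanoyl]oxazolidin-2-one | O=C([C@H]([C@H](O)c1ccc2OC(C)(C)C=Cc2c1OCOCC[Si](C)(C)C)c1ccc2OC(C)(C)[C@H](O[Si](C)(C)C(C)(C)C)Cc2c1OCOC)N1[C@@H](Cc2ccccc2)COC1=O
F6 | step 12 | (1S,2R)-2-[(3R)-3-(tert-butyldimethylsilyloxy)-5-(methoxymethoxy)-2,2-dimethylchroman-6-yl]-1-(2,2-dimethyl-5-{[2-(trimethylsilyl)ethoxy]methoxy}-2H-chromen-6-yl)propane-1,3-diol | OC[C@H]([C@H](O)c1ccc2OC(C)(C)C=Cc2c1OCOCC[Si](C)(C)C)c1ccc2OC(C)(C)[C@H](O[Si](C)(C)C(C)(C)C)Cc2c1OCOC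
F7 | step 3 | 2,2-dimethyl-5-{[2-(trimethylsilyl)ethoxy]methoxy}-2H-chromene | CC1(C)C=Cc2c(OCOCC[Si](C)(C)C)cccc2O1
F8 | step 6 | 5-(methoxymethoxy)-2,2-dimethylchroman-3-ol (racemic) | COCOc1cccc2OC(C)(C)C(O)Cc12
F9 | step 6 | 5-(methoxymethoxy)-2,2-dimethylchroman-3-one | COCOc1cccc2OC(C)(C)C(=O)Cc12
F10 | step 15 | (1S,2R)-3-hydroxy-1-(5-hydroxy-2,2-dimethyl-2H-chromen-6-yl)-2-[(3R)-3-hydroxy-5-(methoxymethoxy)-2,2-dimethylchroman-6-yl]propylboronic ester of diol 15 | OC[C@H]([C@H](B1O[C@]2(C)c3cccc4cccc(c34)[C@]2(C)O1)c1ccc2OC(C)(C)C=Cc2c1O)c1ccc2OC(C)(C)[C@H](O)Cc2c1OCOC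
F11 | step 15 | (3R,4S)-3-[(3R)-3-hydroxy-5-(methoxymethoxy)-2,2-dimethylchroman-6-yl]-8,8-dimethyl-3,4-dihydro-2H,8H-pyrano[2,3-f]chromen-4-ylboronic ester of diol 15 | CC1(C)C=Cc2c(ccc3c2OC[C@@H](c2ccc4OC(C)(C)[C@H](O)Cc4c2OCOC)[C@@H]3B2O[C@]4(C)c5cccc6cccc(c56)[C@]4(C)O2)O1
F12 | step 16 | (3R)-6-[(3R)-8,8-dimethyl-4-(phenylsulfanyl)-3,4-dihydro-2H,8H-pyrano[2,3-f]chromen-3-yl]-2,2-dimethylchromane-3,5-diol (mixture of C4 epimers) | CC1(C)C=Cc2c(ccc3c2OC[C@@H](c2ccc4OC(C)(C)[C@H](O)Cc4c2O)C3Sc2ccccc2)O1
A1 | alternative 1 | 2'-hydroxy-3'-prenyl-4'-(triisopropylsilyloxy)isoflavan-4-yl triethylsilyl ether carrying ring E | CC1(C)C=Cc2c(ccc3c2OC[C@@H](c2ccc(O[Si](C(C)C)(C(C)C)C(C)C)c(CC=C(C)C)c2O)[C@H]3O[Si](CC)(CC)CC)O1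
A2 | alternative 1 | (E)-1-diazo-4-[4-(triethylsilyloxy)-8,8-dimethyl-3,4-dihydro-2H,8H-pyrano[2,3-f]chromen-3-yl]but-3-en-2-one (diazo enone) | CC1(C)C=Cc2c(ccc3c2OC[C@@H](/C=C/C(=O)C=[N+]=[N-])[C@H]3O[Si](CC)(CC)CC)O1
A3 | alternative 1 | triisopropyl[(5-methylhex-4-en-1-yn-1-yl)oxy]silane (siloxyalkyne) | CC(C)=CCC#CO[Si](C(C)C)(C(C)C)C(C)C
A4 | alternative 2 | methyl cis-2-aryl-2,3-dihydrobenzofuran-3-carboxylate containing rings A, C, D, E and F | CC1(C)C=Cc2c(ccc(c2OC(=O)C(C)(C)C)[C@@H]2Oc3c(ccc4c3C[C@@H](O[Si](C)(C)C(C)(C)C)C(C)(C)O4)[C@@H]2C(=O)OC)O1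
A5 | alternative 2 | methyl 2-diazo-2-{(3R)-3-(tert-butyldimethylsilyloxy)-5-[(2,2-dimethyl-5-pivaloyloxy-2H-chromen-6-yl)methoxy]-2,2-dimethylchroman-6-yl}acetate | CC1(C)C=Cc2c(ccc(COc3c(C(=[N+]=[N-])C(=O)OC)ccc4OC(C)(C)[C@H](O[Si](C)(C)C(C)(C)C)Cc34)c2OC(=O)C(C)(C)C)O1
A6 | alternative 3 | 7-(triisopropylsilyloxy)isoflav-3-ene carrying rings D and F | CC(C)[Si](Oc1ccc2C=C(COc2c1)c1ccc2c(c1O[Si](C)(C)C(C)(C)C)C[C@@H](O[Si](C)(C)C(C)(C)C)C(C)(C)O2)(C(C)C)C(C)C
A7 | alternative 3 | 3-(triisopropylsilyloxy)phenol | CC(C)[Si](Oc1cccc(O)c1)(C(C)C)C(C)C
A8 | alternative 3 | 2-[(3R)-3,5-bis(tert-butyldimethylsilyloxy)-2,2-dimethylchroman-6-yl]prop-2-enal | C=C(C=O)c1ccc2c(c1O[Si](C)(C)C(C)(C)C)C[C@@H](O[Si](C)(C)C(C)(C)C)C(C)(C)O2
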